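## Retrosynthetic overview

1. The E-enol ester comes from an (E)-alkenylboron and 3-methylbut-2-enoic acid (Cu C–O coupling); the 1-(2-oxopropyl)-2,5-dihydrofuran comes from a butenolide by lactol formation, Wittig olefination and oxa-Michael closure.
2. Key step: the C6 quaternary centre is made from an exocyclic methylene by MHAT. The tertiary C6 radical is coupled through nickel with a homoprenyl halide, anti to the C7 vinyl group.
3. The cyclohexene ring is closed by a type-2 carbonyl-ene reaction of a 4-formylbutenolide carrying an isopropenyl group; C4 is then inverted (Mitsunobu).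
4. C7 is set by Ir-catalysed allylic alkylation of tetronic acid with rac-2-methylpenta-1,4-dien-3-ol.
5. Ring order: the butenolide is present from the start (tetronic acid), the carbocycle is closed in step 5, and the butenolide is turned into the dihydrofuran in step 9.

Assumption: 2-benzofuran numbering is used throughout (C1 = lactone carbonyl, later the carbon bearing the 2-oxopropyl group; C3 = OCH2; C4 = carbinol; C6 = quaternary carbon; C7 = carbon bearing the two-carbon side chain), the target being (1S,4S,6S,7R) with an E-enol ester; the sense of induction of the iridium catalyst in step 2 is taken by analogy and the enantiomeric ligand is used if it proves opposite.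

## Route

Step 1
Reactants: 1 methacrolein (2-methylprop-2-enal); 2 vinylmagnesium bromide
Product: 3 rac-2-methylpenta-1,4-dien-3-ol
Conditions: THF, −78 to 0 °C; aq. NH4Cl
Reagents that add atoms: none
Why: 1,2-Grignard addition to the enal gives the racemic bis-allylic alcohol, whose stereocentre is erased on ionisation in the next step.

Step 2
Reactants: 3 rac-2-methylpenta-1,4-dien-3-ol; 4 tetronic acid (4-hydroxyfuran-2(5H)-one)
Product: 5 4-hydroxy-3-[(3R)-2-methylpenta-1,4-dien-3-yl]furan-2(5H)-one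
Conditions: [Ir(cod)Cl]2 (3 mol%), (R)-BINOL-derived dibenzazepine phosphoramidite–olefin ligand (12 mol%), 1,2-dichloroethane, 25–40 °C
Reagents that add atoms: none
Why: Proposed new method: iridium-catalysed enantioconvergent allylic substitution of a racemic branched allylic alcohol (closest known type: Ir/phosphoramidite–olefin allylations of carbon nucleophiles with free allylic alcohols), in which tetronic acid (pKa about 4) acts both as the Brønsted acid that ionises the alcohol and as the soft C3 nucleophile; attack at the substituted allyl terminus gives the branched 1,4-diene, any O-allyl tetronate re-ionises and funnels to the C-allyl product, and ligand-controlled facial attack sets C7 as R.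

Step 3
Reactants: 5 4-hydroxy-3-[(3R)-2-methylpenta-1,4-dien-3-yl]furan-2(5H)-one
Product: 6 4-[(3R)-2-methylpenta-1,4-dien-3-yl]-5-oxo-2,5-dihydrofuran-3-yl trifluoromethanesulfonate
Conditions: Tf2O, i-Pr2NEt, CH2Cl2, −78 °C
Reagents that add atoms: trifluoromethanesulfonic anhydride, O=S(=O)(OS(=O)(=O)C(F)(F)F)C(F)(F)F
Why: O-sulfonylation of the vinylogous acid gives the enol triflate as a handle for cross-coupling at C3a; C7 is not touched.

Step 4
Reactants: 6 4-[(3R)-2-methylpenta-1,4-dien-3-yl]-5-oxo-2,5-dihydrofuran-3-yl trifluoromethanesulfonate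
Product: 7 4-[(3R)-2-methylpenta-1,4-dien-3-yl]-5-oxo-2,5-dihydrofuran-3-carbaldehyde
Conditions: Pd(PPh3)4 (5 mol%), CO (1–3 atm), Bu3SnH (slow addition), THF, 50 °C
Reagents that add atoms: carbon monoxide, [C-]#[O+]
Why: Stille-type palladium-catalysed reductive carbonylation (formylation) of the enol triflate by oxidative addition, CO insertion and hydride transfer from tin; the conditions are neutral, which protects the acidic C7–H, and the aldehyde is used at once.

Step 5
Reactants: 7 4-[(3R)-2-methylpenta-1,4-dien-3-yl]-5-oxo-2,5-dihydrofuran-3-carbaldehyde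
Product: 8 (4R,7R)-7-ethenyl-4-hydroxy-6-methylidene-4,5,6,7-tetrahydro-2-benzofuran-1(3H)-one
Conditions: Me2AlCl (1.5 equiv), CH2Cl2, −78 to −20 °C
Reagents that add atoms: none
Why: Lewis-acid-promoted type-2 intramolecular carbonyl-ene reaction of the 1,1-disubstituted alkene (far more nucleophilic than the vinyl group) through a bicyclo[3.3.1]-like transition state, in which the aluminium-bound oxygen must be axial to reach the allylic methyl hydrogen while the C7 vinyl group is pseudoaxial to avoid A(1,2) strain with the isopropenyl methyl and the lactone carbonyl, so the alcohol forms trans to vinyl (4R).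

Step 6
Reactants: 8 (4R,7R)-7-ethenyl-4-hydroxy-6-methylidene-4,5,6,7-tetrahydro-2-benzofuran-1(3H)-one
Product: 10 (4S,7R)-7-ethenyl-4-hydroxy-6-methylidene-4,5,6,7-tetrahydro-2-benzofuran-1(3H)-one, via formate ester 9 (not isolated)
Conditions: PPh3, DIAD, HCO2H, THF, 0 to 25 °C; then K2CO3 (cat.), MeOH, 0 °C
Reagents that add atoms: formic acid, O=CO
Why: Mitsunobu reaction: SN2 displacement of the activated pseudoaxial allylic alcohol by formate inverts C4 to S (ionisation and SN2' are disfavoured by the electron-poor tetrasubstituted butenolide alkene), and mild methanolysis frees the alcohol, now pseudoequatorial and cis to the C7 vinyl group.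

Step 7
Reactants: 10 (4S,7R)-7-ethenyl-4-hydroxy-6-methylidene-4,5,6,7-tetrahydro-2-benzofuran-1(3H)-one; 11 5-bromo-2-methylpent-2-ene
Product: 12 (4S,6S,7R)-7-ethenyl-4-hydroxy-6-methyl-6-(4-methylpent-3-en-1-yl)-4,5,6,7-tetrahydro-2-benzofuran-1(3H)-one
Conditions: Mn(dpm)3 (20 mol%), Ni(acac)2 (10 mol%), PhSiH3 (2 equiv), K2CO3, NaI, 11 (3 equiv), 1,2-dichloroethane/(CF3)2CHOH, 25 °C
Reagents that add atoms: none
Why: Mn/Ni dual-catalytic MHAT hydroalkylation (Markovnikov olefin–alkyl halide cross-coupling): Mn–H delivers a hydrogen atom to the 1,1-disubstituted alkene faster than to the mono- or trisubstituted ones, the tertiary C6 radical is captured by nickel on the face opposite the pseudoaxial C7 vinyl group, and C(sp3)–C(sp3) reductive elimination with the homoprenyl iodide (formed in the flask from 11 and NaI) gives the quaternary centre with the new chain trans to vinyl and the new methyl cis to it (6S).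

Step 8
Reactants: 12 (4S,6S,7R)-7-ethenyl-4-hydroxy-6-methyl-6-(4-methylpent-3-en-1-yl)-4,5,6,7-tetrahydro-2-benzofuran-1(3H)-one
Product: 14 (4S,6S,7R)-4-hydroxy-6-methyl-6-(4-methylpent-3-en-1-yl)-7-[(E)-2-(4,4,5,5-tetramethyl-1,3,2-dioxaborolan-2-yl)ethenyl]-4,5,6,7-tetrahydro-2-benzofuran-1(3H)-one, via catechol boronate 13 (not isolated)
Conditions: Pd2(dba)3 (2.5 mol%), (t-Bu)P(3,5-(t-Bu)2C6H3)2 (6 mol%), B-chlorocatecholborane (3 equiv), LiOTf, Cy2NMe, PhCF3, 70 °C; then pinacol, 25 °C
Reagents that add atoms: B-chlorocatecholborane, ClB1Oc2ccccc2O1; pinacol, CC(C)(O)C(C)(C)O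
Why: Boryl-Heck reaction: zerovalent palladium inserts into the B–Cl bond, anti-Markovnikov borylpalladation of the only monosubstituted alkene and β-hydride elimination give the E-alkenyl catechol boronate, which is transesterified to the pinacol ester; the hydroxyl is borylated transiently by the excess reagent and released on work-up, and no stereocentre is touched.

Step 9
Reactants: 14 (4S,6S,7R)-4-hydroxy-6-methyl-6-(4-methylpent-3-en-1-yl)-7-[(E)-2-(4,4,5,5-tetramethyl-1,3,2-dioxaborolan-2-yl)ethenyl]-4,5,6,7-tetrahydro-2-benzofuran-1(3H)-one; 15 chloroacetone (1-chloropropan-2-one)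
Product: 18 1-{(1S,4S,6S,7R)-4-hydroxy-6-methyl-6-(4-methylpent-3-en-1-yl)-7-[(E)-2-(4,4,5,5-tetramethyl-1,3,2-dioxaborolan-2-yl)ethenyl]-1,3,4,5,6,7-hexahydro-2-benzofuran-1-yl}propan-2-one, via lactol 16 (not isolated), via hydroxy dienone 17 (not isolated)
Conditions: i-Bu2AlH (2.5 equiv), CH2Cl2, −78 °C; Rochelle salt; then Ph3P=CHC(O)CH3 (made from 15 and PPh3 in PhMe at 80 °C, then aq. Na2CO3), PhMe, 70 °C; then DBU (0.2 equiv), 25 °C
Reagents that add atoms: none
Why: Lactone-to-lactol reduction, Wittig olefination of the ring-opened hydroxy enal with the stabilised ylide (E-enone) and base-equilibrated 5-exo oxa-Michael addition of the primary C3 alcohol (the C4 alcohol cannot close without forming a bridgehead alkene); thermodynamic control puts the 2-oxopropyl group trans to the pseudoaxial C7 substituent (1S).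

Step 10
Reactants: 18 1-{(1S,4S,6S,7R)-4-hydroxy-6-methyl-6-(4-methylpent-3-en-1-yl)-7-[(E)-2-(4,4,5,5-tetramethyl-1,3,2-dioxaborolan-2-yl)ethenyl]-1,3,4,5,6,7-hexahydro-2-benzofuran-1-yl}propan-2-one; 19 3-methylbut-2-enoic acid
Product: 21 (E)-2-[(1S,4S,6S,7R)-4-hydroxy-6-methyl-6-(4-methylpent-3-en-1-yl)-1-(2-oxopropyl)-1,3,4,5,6,7-hexahydro-2-benzofuran-7-yl]ethenyl 3-methylbut-2-enoate, via trifluoroborate salt 20 (not isolated)
Conditions: KHF2, MeOH/H2O, 25 °C, evaporate; then 19, CuBr (10 mol%), DMAP (20 mol%), 4 Å MS, O2 (1 atm), CH2Cl2, 40 °C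
Reagents that add atoms: none
Why: Conversion of the pinacol boronate into the trifluoroborate and copper-catalysed aerobic Chan–Lam-type C–O coupling with the carboxylic acid, which retains the E geometry and tolerates the free secondary alcohol and the ketone, so the enol ester is formed last without protecting groups.

## Compound list

1 | methacrolein (2-methylprop-2-enal) | CC(=C)C=O | starting material
2 | vinylmagnesium bromide | C=C[Mg]Br | starting material
3 | rac-2-methylpenta-1,4-dien-3-ol | CC(=C)C(O)C=C | intermediate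
4 | tetronic acid (4-hydroxyfuran-2(5H)-one) | O=C1OCC(O)=C1 | starting material
5 | 4-hydroxy-3-[(3R)-2-methylpenta-1,4-dien-3-yl]furan-2(5H)-one | O=C1OCC(O)=C1[C@H](C=C)C(C)=C | intermediate
6 | 4-[(3R)-2-methylpenta-1,4-dien-3-yl]-5-oxo-2,5-dihydrofuran-3-yl trifluoromethanesulfonate | O=C1OCC(OS(=O)(=O)C(F)(F)F)=C1[C@H](C=C)C(C)=C | intermediate
7 | 4-[(3R)-2-methylpenta-1,4-dien-3-yl]-5-oxo-2,5-dihydrofuran-3-carbaldehyde | O=C1OCC(C=O)=C1[C@H](C=C)C(C)=C | intermediate
8 | (4R,7R)-7-ethenyl-4-hydroxy-6-methylidene-4,5,6,7-tetrahydro-2-benzofuran-1(3H)-one (OH trans to vinyl) | O=C1OCC2=C1[C@H](C=C)C(=C)C[C@H]2O | intermediate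
9 | (4S,7R)-7-ethenyl-6-methylidene-1-oxo-1,3,4,5,6,7-hexahydro-2-benzofuran-4-yl formate | O=C1OCC2=C1[C@H](C=C)C(=C)C[C@@H]2OC=O | intermediate (not isolated)
10 | (4S,7R)-7-ethenyl-4-hydroxy-6-methylidene-4,5,6,7-tetrahydro-2-benzofuran-1(3H)-one (OH cis to vinyl) | O=C1OCC2=C1[C@H](C=C)C(=C)C[C@@H]2O | intermediate
11 | 5-bromo-2-methylpent-2-ene | CC(C)=CCCBr | starting material
12 | (4S,6S,7R)-7-ethenyl-4-hydroxy-6-methyl-6-(4-methylpent-3-en-1-yl)-4,5,6,7-tetrahydro-2-benzofuran-1(3H)-one | O=C1OCC2=C1[C@H](C=C)[C@@](C)(CCC=C(C)C)C[C@@H]2O | intermediate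
13 | (4S,6S,7R)-7-[(E)-2-(1,3,2-benzodioxaborol-2-yl)ethenyl]-4-hydroxy-6-methyl-6-(4-methylpent-3-en-1-yl)-4,5,6,7-tetrahydro-2-benzofuran-1(3H)-one | O=C1OCC2=C1[C@H](/C=C/B3Oc4ccccc4O3)[C@@](C)(CCC=C(C)C)C[C@@H]2O | intermediate (not isolated)
14 | (4S,6S,7R)-4-hydroxy-6-methyl-6-(4-methylpent-3-en-1-yl)-7-[(E)-2-(4,4,5,5-tetramethyl-1,3,2-dioxaborolan-2-yl)ethenyl]-4,5,6,7-tetrahydro-2-benzofuran-1(3H)-one | O=C1OCC2=C1[C@H](/C=C/B3OC(C)(C)C(C)(C)O3)[C@@](C)(CCC=C(C)C)C[C@@H]2O | intermediate
15 | chloroacetone (1-chloropropan-2-one) | CC(=O)CCl | starting material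
16 | (4S,6S,7R)-6-methyl-6-(4-methylpent-3-en-1-yl)-7-[(E)-2-(4,4,5,5-tetramethyl-1,3,2-dioxaborolan-2-yl)ethenyl]-1,3,4,5,6,7-hexahydro-2-benzofuran-1,4-diol (lactol, both C1 epimers) | OC1OCC2=C1[C@H](/C=C/B3OC(C)(C)C(C)(C)O3)[C@@](C)(CCC=C(C)C)C[C@@H]2O | intermediate (not isolated)
17 | (3E)-4-{(3S,5S,6R)-3-hydroxy-2-(hydroxymethyl)-5-methyl-5-(4-methylpent-3-en-1-yl)-6-[(E)-2-(4,4,5,5-tetramethyl-1,3,2-dioxaborolan-2-yl)ethenyl]cyclohex-1-en-1-yl}but-3-en-2-one | CC(=O)/C=C/C1=C(CO)[C@@H](O)C[C@](C)(CCC=C(C)C)[C@H]1/C=C/B2OC(C)(C)C(C)(C)O2 | intermediate (not isolated)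
18 | 1-{(1S,4S,6S,7R)-4-hydroxy-6-methyl-6-(4-methylpent-3-en-1-yl)-7-[(E)-2-(4,4,5,5-tetramethyl-1,3,2-dioxaborolan-2-yl)ethenyl]-1,3,4,5,6,7-hexahydro-2-benzofuran-1-yl}propan-2-one | CC(=O)C[C@@H]1OCC2=C1[C@H](/C=C/B3OC(C)(C)C(C)(C)O3)[C@@](C)(CCC=C(C)C)C[C@@H]2O | intermediate
19 | 3-methylbut-2-enoic acid | CC(C)=CC(=O)O | starting material
20 | potassium trifluoro{(E)-2-[(1S,4S,6S,7R)-4-hydroxy-6-methyl-6-(4-methylpent-3-en-1-yl)-1-(2-oxopropyl)-1,3,4,5,6,7-hexahydro-2-benzofuran-7-yl]ethenyl}borate | CC(=O)C[C@@H]1OCC2=C1[C@H](/C=C/[B-](F)(F)F)[C@@](C)(CCC=C(C)C)C[C@@H]2O.[K+] | intermediate (not isolated)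
21 | (E)-2-[(1S,4S,6S,7R)-4-hydroxy-6-methyl-6-(4-methylpent-3-en-1-yl)-1-(2-oxopropyl)-1,3,4,5,6,7-hexahydro-2-benzofuran-7-yl]ethenyl 3-methylbut-2-enoate | CC(=O)C[C@@H]1OCC2=C1[C@H](/C=C/OC(=O)C=C(C)C)[C@@](C)(CCC=C(C)C)C[C@@H]2O | target

## Step count and risks

Total steps: 10. Longest linear sequence: 10 (from 1 to 21).

Steps most likely to fail:

Step 2 (iridium allylation). Tetronic acid has not been shown in this role; O-allylation, linear products or acid-induced cyclisation of the enol onto the isopropenyl group could dominate. The fallback sets out from 3 and 4 and comes back at 5. Rhenium-catalysed (Re2O7) 1,3-transposition of 3 gives the conjugated primary alcohol (2E)-4-methylpenta-2,4-dien-1-ol F1. Mitsunobu O-alkylation of 4 with it gives 4-{[(2E)-4-methylpenta-2,4-dien-1-yl]oxy}furan-2(5H)-one F2. An enantioselective [3,3]-Claisen rearrangement of this O-allyl vinylogous ester under a chiral guanidinium hydrogen-bond-donor catalyst forms the C7a–C7 bond and gives 5.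

Step 7 (Mn/Ni hydroalkylation, the key step). Capture by nickel may lose to hydrogenation, to MHAT isomerisation of the alkene towards C7, or to reaction at the alkene of the halide. The fallback sets out from 10 and comes back at 12. The same tertiary C6 radical, generated with Fe(acac)3 and PhSiH3, is trapped in a Giese addition by excess acrolein, again anti to the C7 vinyl group, to give 3-[(4S,6S,7R)-7-ethenyl-4-hydroxy-6-methyl-1-oxo-1,3,4,5,6,7-hexahydro-2-benzofuran-6-yl]propanal F3. Wittig olefination with isopropylidenetriphenylphosphorane at −78 °C then gives 12.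

Step 8 (boryl-Heck). The vinyl group is hindered, and β-hydride elimination towards C7 would give an allyl boronate. Metathesis cannot be used on 12, because ring closure onto the homoprenyl alkene would compete. The fallback therefore sets out from 10 and comes back at 14. Cross-metathesis of the vinyl group of 10 with vinylboronic acid pinacol ester (second-generation Grubbs catalyst, CH2Cl2, 40 °C), done before the homoprenyl chain is present, gives (4S,7R)-4-hydroxy-6-methylidene-7-[(E)-2-(4,4,5,5-tetramethyl-1,3,2-dioxaborolan-2-yl)ethenyl]-4,5,6,7-tetrahydro-2-benzofuran-1(3H)-one F4. The step 7 coupling applied to this alkenyl boronate gives 14 directly.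

Further compounds
F1 | step 2 | (2E)-4-methylpenta-2,4-dien-1-ol | CC(=C)/C=C/CO
F2 | step 2 | 4-{[(2E)-4-methylpenta-2,4-dien-1-yl]oxy}furan-2(5H)-one | O=C1OCC(OC/C=C/C(C)=C)=C1
F3 | step 7 | 3-[(4S,6S,7R)-7-ethenyl-4-hydroxy-6-methyl-1-oxo-1,3,4,5,6,7-hexahydro-2-benzofuran-6-yl]propanal | O=C1OCC2=C1[C@H](C=C)[C@@](C)(CCC=O)C[C@@H]2O
F4 | step 8 | (4S,7R)-4-hydroxy-6-methylidene-7-[(E)-2-(4,4,5,5-tetramethyl-1,3,2-dioxaborolan-2-yl)ethenyl]-4,5,6,7-tetrahydro-2-benzofuran-1(3H)-one | O=C1OCC2=C1[C@H](/C=C/B3OC(C)(C)C(C)(C)O3)C(=C)C[C@@H]2O
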